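Cuts, in retrosynthetic order: the C8 ester; C13 (methylene from a hydroxymethylene group); the C14 and C15 carbinols (from a lactone and an ester); C4=C5 (ring-closing olefination); C11–C12 together with C6–C7 (one annulation); C1=C10 (olefination); C9–C10 and O8–C14 (epoxide opening and lactonisation).
Forward order of rings: a temporary 8,14-lactone (step 1), then the target γ-lactone O6–C12–C11–C7–C6 in one annulation (step 7), then the ten-membered carbocycle by olefination at C4=C5 (step 8), then reductive opening of the temporary lactone.
Enabling feature: the lactone oxygen O6 sits on C6 next to C5, so C5–C6–O6–C12 can be brought in as glycolaldehyde phenyl carbonate. Its enamine carbon C6 and carbonate carbon C12 are 1,3-related through O6 and match the β-carbon C7 and α-carbon C11 of an enal, giving a formal [3+2] closure of the ring O6–C12–C11–C7–C6.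
Stereochemistry: C8 comes from (S)-2-vinyloxirane, whose C–O bond is never broken; C7 from the amine catalyst; C6 by equilibration to the trans-lactone; both ring olefins (ring-cis) from Horner–Wadsworth–Emmons (HWE) reactions.
Helpers: O8 and C14 tied as a lactone, C13 carried as a formyl/enol group (activates C11, masks the lactone as an enolate, later exchanged for CH2), phenoxide as leaving group on C12, C15 as an ester.

Key step: step 7

Remark: germacrane numbering of the target is used (oxygen on C6 and C8, C12 the lactone carbonyl, C13 the exocyclic methylene, C14 and C15 the hydroxymethyl carbons); hydroxymethylene lactones are written as enols of unassigned enol geometry; (S)-2-vinyloxirane and allyl phenyl carbonate are taken as purchasable.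

Step 1
Reactants: 1 triethyl phosphonoacetate; 2 (S)-2-vinyloxirane
Product: 3 diethyl [(5R)-5-ethenyl-2-oxooxolan-3-yl]phosphonate (both C3 epimers)
Conditions: NaH, toluene, 0 → 80 °C; aq. NH4Cl
Reagents that add atoms: none
Why: The sodium phosphonoacetate should open the epoxide at its CH2 terminus (SN2) and the secondary alkoxide should lactonise onto the ethyl ester (known epoxide-to-α-phosphono-γ-butyrolactone annulation), so C8 of the target is carried in from 2 with its configuration.

Step 2
Reactants: 1 triethyl phosphonoacetate; 4 2-(2-bromoethyl)-1,3-dioxolane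
Product: 5 ethyl 2-(diethoxyphosphoryl)-4-(1,3-dioxolan-2-yl)butanoate (racemic)
Conditions: NaH, DMF, 0 → 60 °C
Reagents that add atoms: none
Why: C-Alkylation of the sodium salt of 1 with the primary bromide (SN2) should place C1–C3 of the target, as a masked aldehyde, on the future C4.

Step 3
Reactants: 5 ethyl 2-(diethoxyphosphoryl)-4-(1,3-dioxolan-2-yl)butanoate
Product: 6 ethyl 2-(diethoxyphosphoryl)-5-oxopentanoate (racemic)
Conditions: 1 M aq. HCl, acetone, rt
Reagents that add atoms: water, O
Why: Acid-catalysed acetal hydrolysis should free the aldehyde without touching the phosphonate or the ester.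

Step 4
Reactants: 3 diethyl [(5R)-5-ethenyl-2-oxooxolan-3-yl]phosphonate; 6 ethyl 2-(diethoxyphosphoryl)-5-oxopentanoate
Product: 7 ethyl (5E)-2-(diethoxyphosphoryl)-5-[(5R)-5-ethenyl-2-oxooxolan-3-ylidene]pentanoate (both C2 epimers)
Conditions: 3, NaH (1 equiv), THF, 0 °C; then 6, −20 → 0 °C
Reagents that add atoms: none
Why: In this HWE olefination only the more acidic lactone phosphonate 3 is deprotonated, and its reaction with the aldehyde of 6 should give mainly the E-alkylidene lactone (chain anti to the lactone carbonyl), which is the ring-cis C1=C10 geometry of the target.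

Step 5
Reactants: 7 ethyl (5E)-2-(diethoxyphosphoryl)-5-[(5R)-5-ethenyl-2-oxooxolan-3-ylidene]pentanoate
Product: 8 ethyl (5E)-2-(diethoxyphosphoryl)-5-{(5R)-2-oxo-5-[(1E)-3-oxoprop-1-en-1-yl]oxolan-3-ylidene}pentanoate
Conditions: crotonaldehyde (5 equiv), second-generation Grubbs catalyst (5 mol %), CH2Cl2, 40 °C
Reagents that add atoms: (E)-crotonaldehyde, C/C=C/C=O
Why: Olefin cross-metathesis of the monosubstituted vinyl group with excess crotonaldehyde should give the E-enal, the trisubstituted conjugated alkylidene lactone being inert to the catalyst.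

Step 6
Reactants: 9 allyl phenyl carbonate
Product: 10 2-oxoethyl phenyl carbonate
Conditions: O3, CH2Cl2, −78 °C; then PPh3, → rt
Reagents that add atoms: ozone, [O-][O+]=O
Why: Ozonolysis of the terminal alkene with reductive work-up should give the aldehyde and leave the aryl carbonate intact.

Step 7
Reactants: 8 ethyl (5E)-2-(diethoxyphosphoryl)-5-{(5R)-2-oxo-5-[(1E)-3-oxoprop-1-en-1-yl]oxolan-3-ylidene}pentanoate; 10 2-oxoethyl phenyl carbonate
Product: 12 trans-γ-lactone aldehyde carrying the α-hydroxymethylene group (C6, C7 and C8 arranged as in the target), via Michael adduct dialdehyde 11 (not isolated)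
Conditions: (R)-2-[diphenyl(trimethylsilyloxy)methyl]pyrrolidine (20 mol %), PhCO2H (20 mol %), 10 (2 equiv), toluene, 0 °C → rt; then DBU (1.2 equiv), 0 °C; aq. citric acid
Reagents that add atoms: none
Why: Proposed new method: the secondary amine turns 10 into an enamine (nucleophilic C6) and 8 into an iminium ion (electrophilic C7), their Michael union forges C6–C7, and the α-carbon C11 of the resulting enamine (or of aldehyde 11 once enolised by DBU) attacks the phenyl carbonate carbon C12 held on O6 and expels phenoxide to give the hydroxymethylene lactone. The closest known reactions are the amine-catalysed Michael addition of aldehyde enamines to iminium-activated enals that opens Robinson-type organocascades, and the intramolecular C-acylation of an enolate by an aryl ester or carbonate (Baker–Venkataraman rearrangement, Hauser annulation); new is their union into a formal [3+2] annulation of an O-acylated glycolaldehyde across the α,β-bond of an enal. The only ring closed is the γ-lactone O6–C12–C11–C7–C6, by 5-exo-trig attack of C11 on the carbonate carbonyl, the competing O-acylation needing a seven-membered transition state. C7 is set by the catalyst, whose diphenyl(silyloxy)methyl group blocks one face of the E,s-trans iminium ion so that C6 adds to the other (by this model the R catalyst gives the target configuration next to the fixed C8 centre), C6 is not fixed kinetically but equilibrates through the enol of the α-acyloxy aldehyde to the trans-4,5-disubstituted lactone, and C11 ends as an enol carbon. The step needs chemoselectivity between two aldehydes, secured because only 10 forms a simple enamine while 8 can only give a dienamine through its hindered tertiary C8–H, and it needs the enal to outrun the alkylidene lactone of 8 as acceptor, secured by iminium activation. The acidity of the hydroxymethylene lactone (a vinylogous carboxylic acid) should make the sequence irreversible and draw all C6 diastereomers of 11 into one product.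

Step 8
Reactants: 12 trans-γ-lactone aldehyde carrying the α-hydroxymethylene group
Product: 13 ten-membered dilactone ethyl ester (6,12- and 8,14-lactones, C4=C5 and C1=C10 both ring-cis, C15 as CO2Et)
Conditions: LiCl, DBU, MeCN, rt, slow addition (final 0.002 M); aq. citric acid
Reagents that add atoms: none
Why: Intramolecular HWE olefination under mild LiCl/DBU conditions should close the ten-membered ring at C4=C5 as the E-enoate (ring-cis, the less strained isomer), while the hydroxymethylene lactone sits as its unreactive enolate and C6 stays in the thermodynamic trans arrangement.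

Step 9
Reactants: 13 ten-membered dilactone ethyl ester
Product: 15 hydroxymethylene lactone triol (free 8-OH, 14-OH and 15-OH), via sodium enolate 14 (not isolated)
Conditions: NaH (1.05 equiv), THF, 0 °C; i-Bu2AlH (7 equiv), −78 → 0 °C; aq. potassium sodium tartrate
Reagents that add atoms: none
Why: Once the vinylogous acid is converted into its sodium enolate, which hydride does not attack (enolate as protecting group), i-Bu2AlH should reduce the ethyl enoate and the α-alkylidene lactone by 1,2-addition to the two primary allylic alcohols and free the C8 hydroxyl.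

Step 10
Reactants: 15 hydroxymethylene lactone triol
Product: 16 α-methylene lactone triol (the target without its ester)
Conditions: 37 % aq. CH2O, K2CO3, THF, 0 °C
Reagents that add atoms: formaldehyde, C=O
Why: In this deformylative methylenation (a known conversion of α-hydroxymethylene lactones), aldol addition of the enolate to formaldehyde at C11, transfer of the formyl group to the new alkoxide and β-elimination of formate should give the α-methylene lactone.

Step 11
Reactants: 16 α-methylene lactone triol
Product: 17 14,15-bis(tert-butyldimethylsilyl) ether of 16 (free 8-OH)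
Conditions: TBSCl (2.1 equiv), imidazole, DMF, −20 °C
Reagents that add atoms: tert-butyldimethylsilyl chloride, CC(C)(C)[Si](C)(C)Cl
Why: The two primary allylic hydroxyls should be silylated much faster than the hindered secondary C8 hydroxyl.

Step 12
Reactants: 17 14,15-bis(tert-butyldimethylsilyl) ether of 16
Product: 18 8-O-(3-methylbutanoyl) derivative of 17
Conditions: 3-methylbutanoic anhydride, DMAP, Et3N, CH2Cl2, 0 °C → rt
Reagents that add atoms: 3-methylbutanoic anhydride, CC(C)CC(=O)OC(=O)CC(C)C
Why: DMAP-catalysed acylation of the remaining secondary alcohol should install the 3-methylbutanoate with retention at C8.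

Step 13
Reactants: 18 8-O-(3-methylbutanoyl) derivative of 17
Product: 19 target, (6R,7R,8R)-configured 8-O-(3-methylbutanoyl)-14,15-dihydroxy-germacra-1(10),4,11(13)-trien-12,6-olide
Conditions: HF·pyridine, pyridine, THF, 0 °C
Reagents that add atoms: none
Why: Buffered fluoride should cleave both primary silyl ethers without acyl migration or attack on the α-methylene lactone.

Compound list
1 | triethyl phosphonoacetate | CCOC(=O)CP(=O)(OCC)OCC | starting material
2 | (S)-2-vinyloxirane | C=C[C@H]1CO1 | starting material
3 | diethyl [(5R)-5-ethenyl-2-oxooxolan-3-yl]phosphonate (both C3 epimers) | C=C[C@H]1CC(P(=O)(OCC)OCC)C(=O)O1 | intermediate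
4 | 2-(2-bromoethyl)-1,3-dioxolane | BrCCC1OCCO1 | starting material
5 | ethyl 2-(diethoxyphosphoryl)-4-(1,3-dioxolan-2-yl)butanoate (racemic) | CCOC(=O)C(CCC1OCCO1)P(=O)(OCC)OCC | intermediate
6 | ethyl 2-(diethoxyphosphoryl)-5-oxopentanoate (racemic) | CCOC(=O)C(CCC=O)P(=O)(OCC)OCC | intermediate
7 | ethyl (5E)-2-(diethoxyphosphoryl)-5-[(5R)-5-ethenyl-2-oxooxolan-3-ylidene]pentanoate (both C2 epimers) | C=C[C@H]1C/C(=C\CCC(C(=O)OCC)P(=O)(OCC)OCC)C(=O)O1 | intermediate
8 | ethyl (5E)-2-(diethoxyphosphoryl)-5-{(5R)-2-oxo-5-[(1E)-3-oxoprop-1-en-1-yl]oxolan-3-ylidene}pentanoate (both C2 epimers) | O=C/C=C/[C@H]1C/C(=C\CCC(C(=O)OCC)P(=O)(OCC)OCC)C(=O)O1 | intermediate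
9 | allyl phenyl carbonate | C=CCOC(=O)Oc1ccccc1 | starting material
10 | 2-oxoethyl phenyl carbonate | O=CCOC(=O)Oc1ccccc1 | intermediate
11 | Michael adduct: 1,5-dialdehyde with the phenyl carbonate on C6 (C6 epimers; C7 and C8 as in the target; not isolated) | O=CC(OC(=O)Oc1ccccc1)[C@H](CC=O)[C@H]1C/C(=C\CCC(C(=O)OCC)P(=O)(OCC)OCC)C(=O)O1 | intermediate
12 | trans-γ-lactone (O6–C12–C11–C7–C6) with CHO on C6, hydroxymethylene on C11 and the (5R)-alkylidene lactone on C7 | O=C[C@H]1OC(=O)C(=CO)[C@@H]1[C@H]2C/C(=C\CCC(C(=O)OCC)P(=O)(OCC)OCC)C(=O)O2 | intermediate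
13 | ten-membered dilactone ethyl ester (6,12-lactone with 13-hydroxymethylene, 8,14-lactone, C15 as CO2Et, both ring olefins ring-cis) | OC=C1C(=O)O[C@@H]2/C=C(/C(=O)OCC)CC/C=C(/C(=O)O3)C[C@@H]3[C@@H]12 | intermediate
14 | sodium enolate of 13 (not isolated) | [Na+].[O-]C=C1C(=O)O[C@@H]2/C=C(/C(=O)OCC)CC/C=C(/C(=O)O3)C[C@@H]3[C@@H]12 | intermediate
15 | 13-hydroxymethylene-6,12-lactone with free 8-, 14- and 15-hydroxyls | OC=C1C(=O)O[C@@H]2/C=C(/CO)CC/C=C(/CO)C[C@@H](O)[C@@H]12 | intermediate
16 | α-methylene lactone triol (8-deacyl target) | C=C1C(=O)O[C@@H]2/C=C(/CO)CC/C=C(/CO)C[C@@H](O)[C@@H]12 | intermediate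
17 | 14,15-bis(tert-butyldimethylsilyl) ether of 16 | C=C1C(=O)O[C@@H]2/C=C(/CO[Si](C)(C)C(C)(C)C)CC/C=C(/CO[Si](C)(C)C(C)(C)C)C[C@@H](O)[C@@H]12 | intermediate
18 | 8-O-(3-methylbutanoyl) derivative of 17 | C=C1C(=O)O[C@@H]2/C=C(/CO[Si](C)(C)C(C)(C)C)CC/C=C(/CO[Si](C)(C)C(C)(C)C)C[C@@H](OC(=O)CC(C)C)[C@@H]12 | intermediate
19 | target (CNP0199826.1) | C=C1C(=O)O[C@@H]2/C=C(/CO)CC/C=C(/CO)C[C@@H](OC(=O)CC(C)C)[C@@H]12 | target

Total step count: 13. Longest linear sequence: 11 steps (steps 2, 3, 4, 5, 7, 8, 9, 10, 11, 12, 13).

Steps most likely to fail

Step 7 (proposed new method). What may go wrong: the enamine of 10 may self-condense or the catalyst may be acylated by the carbonate; the enal may lose its C8 configuration through dienamine formation; the catalyst may be mismatched with the C8 centre and give poor facial selectivity at C7; or the sequence may stall at 11 without acyl transfer. The fallback uses known chemistry and sets out from 8. An N-heterocyclic-carbene-catalysed homoenolate annulation of 8 with 2,2-dimethoxyacetaldehyde (chiral triazolium precatalyst, DBU, THF) should give the γ-lactone dimethyl acetal F1, whose lactone carbonyl is the former aldehyde carbon of 8. Claisen formylation (NaH, ethyl formate, THF) should then give the hydroxymethylene lactone acetal F2. Aqueous trifluoroacetic acid should free the C5 aldehyde, with C6 equilibrating to the trans-lactone, and the route is rejoined at 12.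

Step 8. What may go wrong: intermolecular olefination to oligomers, or a slow closure against the rigid trans-lactone and the bridging 8,14-lactone. The fallback closes the same bond by metathesis instead of olefination and sets out from 8. HWE reaction of the phosphonate of 8 with aqueous formaldehyde (K2CO3) should give the 2-substituted acrylate enal F3. Annulation of F3 with 10 as in step 7 should give the acrylate lactone aldehyde F4. Takai–Lombardo methylenation (CH2Br2, Zn, TiCl4) should convert the C5 aldehyde into a vinyl group, giving the vinyl acrylate F5. Ring-closing metathesis between the vinyl group and the acrylate (second-generation Grubbs catalyst, toluene, 80 °C, high dilution) should form C4=C5, and the route is rejoined at 13.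

Step 10. What may go wrong: under base the free C8 hydroxyl may add to the new exocyclic methylene or take over the lactone carbonyl (translactonisation to the 8,12-lactone). The fallback makes the methylene last and sets out from 15. Excess TBSCl with imidazole should silylate both primary hydroxyls and the enol, giving the tris-silyl compound F6. 3-Methylbutanoic anhydride with DMAP should acylate the C8 hydroxyl, giving the ester F7. HF·pyridine should remove the three silyl groups, giving the hydroxymethylene lactone diol ester F8. Deformylative methylenation (aq. CH2O, K2CO3, 0 °C) should then give 19 directly.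

Further compounds
F1 | step 7 | γ-lactone dimethyl acetal (as 12, but C11 is CH2 and C5 is CH(OMe)2; C6 epimers) | COC(OC)C1OC(=O)C[C@@H]1[C@H]2C/C(=C\CCC(C(=O)OCC)P(=O)(OCC)OCC)C(=O)O2
F2 | step 7 | hydroxymethylene lactone dimethyl acetal (as 12, but C5 is CH(OMe)2; C6 epimers) | COC(OC)C1OC(=O)C(=CO)[C@@H]1[C@H]2C/C(=C\CCC(C(=O)OCC)P(=O)(OCC)OCC)C(=O)O2
F3 | step 8 | ethyl (5E)-2-methylidene-5-{(5R)-2-oxo-5-[(1E)-3-oxoprop-1-en-1-yl]oxolan-3-ylidene}pentanoate | O=C/C=C/[C@H]1C/C(=C\CCC(=C)C(=O)OCC)C(=O)O1
F4 | step 8 | acrylate analogue of 12 (C4 as C(=CH2)CO2Et in place of the phosphonate) | O=C[C@H]1OC(=O)C(=CO)[C@@H]1[C@H]2C/C(=C\CCC(=C)C(=O)OCC)C(=O)O2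
F5 | step 8 | vinyl analogue of F4 (C5 aldehyde replaced by CH=CH2) | C=C[C@H]1OC(=O)C(=CO)[C@@H]1[C@H]2C/C(=C\CCC(=C)C(=O)OCC)C(=O)O2
F6 | step 10 | 14,15-bis(tert-butyldimethylsilyl) ether and enol silyl ether of 15 | CC(C)(C)[Si](C)(C)OC=C1C(=O)O[C@@H]2/C=C(/CO[Si](C)(C)C(C)(C)C)CC/C=C(/CO[Si](C)(C)C(C)(C)C)C[C@@H](O)[C@@H]12
F7 | step 10 | 8-O-(3-methylbutanoyl) derivative of F6 | CC(C)(C)[Si](C)(C)OC=C1C(=O)O[C@@H]2/C=C(/CO[Si](C)(C)C(C)(C)C)CC/C=C(/CO[Si](C)(C)C(C)(C)C)C[C@@H](OC(=O)CC(C)C)[C@@H]12
F8 | step 10 | 13-hydroxymethylene lactone 14,15-diol 8-(3-methylbutanoate) | OC=C1C(=O)O[C@@H]2/C=C(/CO)CC/C=C(/CO)C[C@@H](OC(=O)CC(C)C)[C@@H]12
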